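All constants stand for no real mixture; the rest is arithmetic.

Count the unbound D by the part of it that stands as D itself.

D 0.050 M; J 0.0350 M; time 1.0 h

    D ⇌ E (K1 = 4.7, k1 = 2.49 min⁻¹)
    D + J → D.J (k2 = 78.8 M⁻¹ min⁻¹)
    D ⇌ L (K3 = 3.0, k3 = 0.173 min⁻¹)
    D.J ⇌ Z (K4 = 2.8, k4 = 1.41 min⁻¹)

- which holds at 1.0 h: what has brought the reaction to rest, or that it has not come to rest (it is still moving / forward and back rates have come level / all of D has reacted / J has run out first)
- share of the D used up at 1.0 h
- E at 1.0 h, in percent of the D charged
- Z at 1.0 h, in percent of the D charged
- D.J at 1.0 h, in percent of the D charged

- the reaction counts as stopped when no species that holds the D changes by six tenths of a point or more over the second half of the time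
- run time (flask): 1.0 h

[J] is charged below [D] and the capture step has no way back, so J is the limiting reagent, and once J is consumed the bound forms D.J and Z hold 70.0 % of the D charged. The fourth step relaxes with a half-life of 0.362 min, short against 1.0 h, so Z stands at 2.8 times D.J, which gives Z 51.6 % and D.J 18.4 %. Among the unbound D, E and L, the first and third steps relax with half-lives of 0.230 min and 0.0501 h, also short against the time. Hence the free share of D, the fraction of the unbound pool standing as D once those two steps are level, is 11.5 %. My reckoning therefore leaves D at 3.45 % of the charge, a conversion of 96.6 %, with E at 16.2 %.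

The weak link is the claim that J is consumed in time. With [D] held at its rest value of 0.00172 M, capture of J is pseudo-first-order with a rate constant k2[D] of 0.136 min⁻¹. On that reckoning the J left at 0.500 h is worth 1.18 % of the D charged, over the stop mark. But that [D] is too low while J lasts, since the unbound pool starts at 0.050 M, above the 0.0150 M at which it comes to rest. With [D] taken as the free share of the sum of that rest pool and [J], the ratio of [J] to that sum decays at the same rate from 70.0 %, which scales late J by 30.0 %, to 0.509 % of its charge at 0.500 h, worth 0.356 % of the D charged and under the mark. I commit to J running out first.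

The forecast says J has run out first, with conversion 96.6 %, E 16.2 %, Z 51.6 % and D.J 18.4 %, and it names “the slow release from L the only real doubt”.

In the simulation of the flask the outcome is: J has run out first, with conversion 96.6 %, E 16.2 %, Z 51.6 % and D.J 18.4 %. In that flask J reads 0.320 % of its charge at 0.500 h, lower than reckoned, and 0.0054 % at 1.00 h.

The neighbour flask, charged with 0.021 M of J, has the same free share but a bound part of 42.0 %. The reckoning puts its D at 6.67 %, E at 31.3 % and Z at 30.9 %. Simulated, the neighbour flask holds J at 0 %, D at 6.68 %, E at 31.4 % and Z at 30.9 %, a conversion of 93.3 %.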